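The reciprocal minute is the unit here: in each minute, one molecule of free monomer either stays free or enters a chain.

- larch: free monomer 2 M; initiator 4.2 mM; the very flask that is asked about, followed so far
- flask: free monomer 2.0 M; initiator 4.2 mM; time 40 min

larch run (percent of the free monomer charged)

| time / min | monomer in chains / % | free monomer / % |
|---|---|---|
| 5.00 | 2.0 | 96.2 |
| 10.0 | 7.4 | 90.0 |
| 15.0 | 11.5 | 87.7 |
| 20.0 | 19.0 | 81.5 |

(standard deviation of a reading: 1 percentage point)



- monomer in chains present at 40 min, in percent of the free monomer charged
- free monomer present at 40 min, in percent of the free monomer charged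

At 20.0 min the two columns of the larch run add up to 100.5 %, so no side loss shows. The free fraction f can therefore be read as the mean of the free column and what the chains column leaves: 97.1 % at 5.00 min, 81.2 % at 20.0 min. Between those two readings the chance per minute c, defined as ln(earlier f / later f) divided by the minutes between them, reads 0.0119 min⁻¹, an average over that stretch. The opening stretch up to 5.00 min reads slower, at 0.00589 min⁻¹, so it is set aside. A molecule free at 20.0 min then stays free until 40 min with chance exp(−c × elapsed minutes) = 78.9 %, so this reckoning gives 64.1 % free and 35.9 % in chains.

The forecast, holding “so monomer simply moves into chains”, gives 36 % in chains (30 % to 44 %) and 64 % free (56 % to 70 %).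

The flask gives 39.7 % in chains and 60.3 % free at 40 min. Between 20.0 min and 40 min initiator fell from 4.08 % to 0.548 % of its charge, while living end stood at 0.00364 M and then 0.00386 M. Read across that stretch, from 81.0 % free to the result, c comes to 0.0147 min⁻¹, higher than the 0.0119 min⁻¹ of the earlier stretch.

    free monomer + initiator → living end + monomer in chains (k = 0.106 L mol⁻¹ min⁻¹)
    free monomer + living end → monomer in chains + living end, rate k2*[living end]*[free monomer] (k = 3.89 L mol⁻¹ min⁻¹)
    2 initiator → spent initiator (k = 5.30 L mol⁻¹ min⁻¹)
    initiator ⇌ dormant form (K = 0.414, k = 0.311 min⁻¹)

The neighbour flask is this flask read at 2.5 h: with c at 0.0147 min⁻¹, a molecule free at 40 min stays free with chance 19.8 %, which leaves 11.9 % free. The computed neighbour flask holds 11.4 % free and 88.6 % in chains.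

The data are calculated for substances that don't exist, and the scatter is random.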